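**Strategy.** The target is cut into two C10 terpenes (dictyol numbering): (R)-limonene gives C1–C6, C9, C10, C18 and C20; (R)-linalool gives C7, C8 and the side chain C11–C17, C19. Everything rests on making the oxolane (O, C11, C12, C13, C14) last, from an oxane (O, C11–C15) that can be built with full stereocontrol. In one operation the ring oxygen, whose O–C15 bond lies antiperiplanar to an equatorial C14 triflate, displaces the triflate, and acetate opens the resulting bicyclic oxonium ion at tertiary C15. This contracts the ring, inverts C14 and installs the hindered tertiary acetate. The precursor is a 3-hydroxy-2,2-dimethyloxane bearing the hydroazulenone at C11.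

Key step: step 14

Remarks. Atom numbers are those of the dictyol skeleton: hydroazulene C1–C10 with ring fusion C1/C5, methyl C18 on C4, carbinol C6, C7 bearing the side chain, methylene C20 on C10; side chain C11 (methyl C19), C12, C13, C14, C15 (methyls C16, C17). The α face is the face of H1 and H5. Assumption: (R)-linalool of high enantiomeric purity, (4R)-limonene 1,2-oxide (cis/trans mixture) and the enantiomer of the D-fructose-derived Shi ketone are taken as catalogue chemicals.

Step 1
Reactants: 1 (R)-linalool
Product: 2 (3R,6S)-6,7-epoxylinalool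
Conditions: ent-Shi ketone (0.3 equiv), Oxone (2KHSO5·KHSO4·K2SO4), K2CO3, Bu4NHSO4, MeCN/CH2(OMe)2, aq Na2B4O7 buffer (pH 10.5), 0 °C
Reagents that add atoms: potassium peroxymonosulfate KHSO5, [K+].[O-]S(=O)(=O)OO
Why: Shi asymmetric epoxidation, in which the chiral dioxirane attacks the electron-rich trisubstituted 6,7-alkene in preference to the vinyl group through a spiro transition state, the ketone enantiomer being chosen so that oxygen is delivered to the face giving the 6S epoxide (reagent control) while C3 is untouched.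

Step 2
Reactants: 2 (3R,6S)-6,7-epoxylinalool
Product: 3 (3S,6R)-6-ethenyl-2,2,6-trimethyl-3-(triisopropylsilyloxy)oxane
Conditions: i-Pr3SiOTf (1.5 equiv), 2,6-lutidine (3 equiv), MeNO2, 0 °C
Reagents that add atoms: triisopropylsilyl trifluoromethanesulfonate, CC(C)[Si](OS(=O)(=O)C(F)(F)F)(C(C)C)C(C)C
Why: Silyl triflate-promoted 6-endo epoxide-opening cyclisation, in which silylation of the epoxide oxygen loosens the bond to the tertiary carbon so that the tertiary hydroxyl (too hindered to be silylated by this bulky reagent) attacks there in a chair transition state; the secondary carbon keeps its C–O bond (3S) and the silyloxy group ends up equatorial and cis to the C6 methyl group.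

Step 3
Reactants: 3 (3S,6R)-6-ethenyl-2,2,6-trimethyl-3-(triisopropylsilyloxy)oxane
Product: 4 1-[(2R,5S)-2,6,6-trimethyl-5-(triisopropylsilyloxy)oxan-2-yl]ethan-1-one
Conditions: PdCl2(Quinox) (5 mol%; Quinox = 2-(4,5-dihydrooxazol-2-yl)quinoline), AgSbF6 (12 mol%), aq t-BuOOH, CH2Cl2, 0 °C to rt
Reagents that add atoms: tert-butyl hydroperoxide, CC(C)(C)OO
Why: Tsuji–Wacker oxidation in its hydroperoxide-mediated, ligand-controlled variant, which should give the methyl ketone (Markovnikov) even from an allylic ether where chloride/copper systems leak to the aldehyde, without touching a stereocentre.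

Step 4
Reactants: 4 1-[(2R,5S)-2,6,6-trimethyl-5-(triisopropylsilyloxy)oxan-2-yl]ethan-1-one
Product: 6 vinyl triflate 1-[(2R,5S)-2,6,6-trimethyl-5-(triisopropylsilyloxy)oxan-2-yl]ethenyl trifluoromethanesulfonate, via potassium enolate 5 (not isolated)
Conditions: KN(SiMe3)2, THF, −78 °C; PhNTf2, −78 to 0 °C
Reagents that add atoms: N-phenylbis(trifluoromethanesulfonimide), O=S(=O)(N(c1ccccc1)S(=O)(=O)C(F)(F)F)C(F)(F)F
Why: Enol triflate formation, regiochemically unambiguous because the ketone can enolise only towards the methyl group (the other α-carbon is quaternary), O-sulfonylation of the potassium enolate giving the 1,1-disubstituted vinyl triflate.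

Step 5
Reactants: 7 (4R)-limonene 1,2-oxide
Product: 8 (3R)-6-oxo-3-(prop-1-en-2-yl)heptanal
Conditions: H5IO6, THF/H2O, 0 °C to rt
Reagents that add atoms: water, O
Why: Periodate cleavage, in which acid-mediated opening of the epoxide to the 1,2-diol is followed by glycol cleavage to the keto aldehyde, the isopropenyl group being inert and the stereocentre (β to the aldehyde, γ to the ketone) not enolisable.

Step 6
Reactants: 8 (3R)-6-oxo-3-(prop-1-en-2-yl)heptanal
Product: 9 (5S)-2-methyl-5-(prop-1-en-2-yl)cyclopent-1-ene-1-carbaldehyde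
Conditions: piperidine, AcOH (each 0.2 equiv), toluene, 80 °C
Reagents that add atoms: none
Why: Intramolecular aldol condensation under amine/acid catalysis, in which the enamine of the aldehyde attacks the methyl ketone to close the five-membered ring and dehydration gives the tetrasubstituted enal, the allylic stereocentre staying as it is.

Step 7
Reactants: 9 (5S)-2-methyl-5-(prop-1-en-2-yl)cyclopent-1-ene-1-carbaldehyde
Product: 10 (5R)-5-(3-chloroprop-1-en-2-yl)-2-methylcyclopent-1-ene-1-carbaldehyde (same spatial arrangement as in 9)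
Conditions: Ca(OCl)2, CO2 (dry ice), CH2Cl2/H2O, 0 °C
Reagents that add atoms: calcium hypochlorite Ca(OCl)2, [Ca+2].[O-]Cl.[O-]Cl
Why: Ene-type allylic chlorination by hypochlorous acid made in situ, which attacks the terminus of the electron-rich 1,1-disubstituted alkene with loss of a methyl hydrogen (as known for the isopropenyl group of carvone) and leaves the electron-poor conjugated ring alkene and the stereocentre alone.

Step 8
Reactants: 10 (5R)-5-(3-chloroprop-1-en-2-yl)-2-methylcyclopent-1-ene-1-carbaldehyde
Product: 11 (5R)-2-methyl-5-[3-(trimethylsilyl)prop-1-en-2-yl]cyclopent-1-ene-1-carbaldehyde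
Conditions: Me3SiSiMe3, Pd(dba)2 (5 mol%), LiCl, DMF, 60–80 °C
Reagents that add atoms: hexamethyldisilane, C[Si](C)(C)[Si](C)(C)C
Why: Palladium-catalysed silylation of an allylic chloride with a disilane, in which zerovalent palladium forms a π-allyl complex with two equivalent termini and Si–Si transmetalation followed by reductive elimination gives the allylsilane, the enal and the stereocentre being unaffected.

Step 9
Reactants: 6 vinyl triflate; 11 (5R)-2-methyl-5-[3-(trimethylsilyl)prop-1-en-2-yl]cyclopent-1-ene-1-carbaldehyde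
Product: 12 dienol 1-[(5R)-2-methyl-5-[3-(trimethylsilyl)prop-1-en-2-yl]cyclopent-1-en-1-yl]-2-[(2R,5S)-2,6,6-trimethyl-5-(triisopropylsilyloxy)oxan-2-yl]prop-2-en-1-ol (both carbinol epimers)
Conditions: CrCl2 (4 equiv), NiCl2 (2 mol%), DMF, rt
Reagents that add atoms: none
Why: Nozaki–Hiyama–Kishi coupling, in which zerovalent nickel inserts into the vinyl C–OTf bond, transmetalation to trivalent chromium gives a vinylchromium species that adds 1,2 to the aldehyde (forming the C6–C7 bond) and tolerates the allylic ether, the silyl ether and the allylsilane; the new carbinol centre forms as a mixture and is erased in step 10.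

Step 10
Reactants: 12 dienol
Product: 13 dienone 1-[(5R)-2-methyl-5-[3-(trimethylsilyl)prop-1-en-2-yl]cyclopent-1-en-1-yl]-2-[(2R,5S)-2,6,6-trimethyl-5-(triisopropylsilyloxy)oxan-2-yl]prop-2-en-1-one
Conditions: Dess–Martin periodinane, NaHCO3, CH2Cl2, 0 °C to rt
Reagents that add atoms: none
Why: Dess–Martin oxidation of the bis-allylic alcohol under buffered conditions that should leave the allylsilane and the silyl ether intact, removing the C6 carbinol centre.

Step 11
Reactants: 13 dienone
Product: 15 cis ketone 1-[(1R,5R)-2-methyl-5-[3-(trimethylsilyl)prop-1-en-2-yl]cyclopent-2-en-1-yl]-2-[(2R,5S)-2,6,6-trimethyl-5-(triisopropylsilyloxy)oxan-2-yl]prop-2-en-1-one, via potassium dienolate 14 (not isolated)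
Conditions: KN(SiMe3)2 (1.2 equiv), THF, −78 °C (13 added to the base); AcOH, −78 °C
Reagents that add atoms: none
Why: Deconjugative kinetic protonation, in which the amide base (no α′ hydrogen being available) removes a γ hydrogen at ring carbon C3 to give the extended dienolate with the endocyclic C3=C4 bond, and acetic acid protonates it at the α-carbon C5 from the face anti to the neighbouring allyl group on C1, giving the β,γ-unsaturated ketone with acyl and allyl groups cis (C5 set, 5R in dictyol numbering).

Step 12
Reactants: 15 cis ketone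
Product: 17 hydroazulenone (1R,5R,7S)-4-methyl-10-methylidene-7-[(2R,5S)-2,6,6-trimethyl-5-(triisopropylsilyloxy)oxan-2-yl]-cis-bicyclo[5.3.0]dec-3-en-6-one (dictyol numbering; H1, H5, H7 all α), via titanium enolate 16 (not isolated)
Conditions: TiCl4 (1.5 equiv), CH2Cl2, −78 °C; MeOH, −78 °C
Reagents that add atoms: none
Why: Intramolecular Hosomi–Sakurai 1,4-addition, in which the allylsilane terminus attacks C8 of the TiCl4-complexed vinyl ketone to close the seven-membered ring (the cis acyl/allyl relationship fixes the cis ring fusion and loss of silicon leaves the exocyclic methylene C20), and the titanium enolate is then protonated at C7 on the face anti to the C5–C4 bond, which allylic strain with the O–Ti group holds pseudo-axial, so that H7 ends up cis to H5 (the α,α′-cis ketone, also the more stable epimer).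

Step 13
Reactants: 17 hydroazulenone
Product: 18 hydroxy ketone (1R,5R,7S)-7-[(2R,5S)-5-hydroxy-2,6,6-trimethyloxan-2-yl]-4-methyl-10-methylidene-cis-bicyclo[5.3.0]dec-3-en-6-one (dictyol numbering)
Conditions: HF·pyridine, pyridine, THF, 0 °C to rt
Reagents that add atoms: none
Why: Fluoride-mediated desilylation under buffered conditions mild enough not to move the β,γ-double bond or the exocyclic methylene, with no stereocentre touched.

Step 14
Reactants: 18 hydroxy ketone
Product: 21 keto acetate 2-[(2R,5R)-5-methyl-5-[(1R,5R,7S)-4-methyl-10-methylidene-6-oxo-cis-bicyclo[5.3.0]dec-3-en-7-yl]oxolan-2-yl]propan-2-yl acetate, via triflate 19 (not isolated), via oxonium triflate 20 (not isolated)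
Conditions: Tf2O (1.2 equiv), 2,6-di-tert-butyl-4-methylpyridine (2 equiv), CH2Cl2, −78 °C; Bu4NOAc (5 equiv), −78 to 0 °C
Reagents that add atoms: tetrabutylammonium acetate, CCCC[N+](CCCC)(CCCC)CCCC.CC(=O)[O-]
Why: The equatorial C14 hydroxyl is triflated and, in the chair that keeps the hydroazulenyl group equatorial, the ring O–C15 bond lies antiperiplanar to C14–OTf, so the ring oxygen displaces triflate from the rear to give the 1-oxoniabicyclo[3.1.0]hexane ion 20, which acetate opens at tertiary C15 to release the oxolane with the acetoxy group already in place. The closest known reaction type is the solvolytic ring contraction of pyranoid sulfonates that carry an equatorial leaving group next to the ring oxygen (for instance 2-O-triflyl pyranosides to 2,5-anhydro sugars), the reverse of the known oxolane-to-oxane ring expansion through the same oxonium ions. The oxolane closes by O–C14 bond formation in a 5-exo-tet sense (3-exo-tet for the transient three-membered oxonium ring). C14 is set by stereospecific inversion (S in the oxane, R in the oxolane), while C11 keeps its C–O bond and configuration and C15 is not stereogenic. The step needs participation of the ring oxygen instead of methyl shift, hydride shift or elimination, which the antiperiplanar geometry secures, and opening of the oxonium ion at C15 instead of C14 or C11, which is secured because C15 is tertiary and only its cleavage releases the strain of the three-membered ring. The hindered pyridine base and the low temperature should keep the β,γ-unsaturated ketone and the exocyclic methylene untouched.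

Step 15
Reactants: 21 keto acetate
Product: 22 target (1R,5R,6S,7R,11R,14R; dictyol numbering)
Conditions: LiBH(s-Bu)3, THF, −78 °C; H2O
Reagents that add atoms: none
Why: Ketone reduction under steric approach control, in which the bulky trialkylborohydride should reach C6 from the α face past H5 and H7, anti to the C5–C4 bond and the C11 substituent that flank the β face, giving the all-cis 6β-alcohol (6S) while the hindered tertiary acetate is not reduced at −78 °C.

**Compound list**

1 | (R)-linalool, (3R)-3,7-dimethylocta-1,6-dien-3-ol | C=C[C@](C)(O)CCC=C(C)C | starting material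
2 | (3R,6S)-6,7-epoxylinalool, (3R)-5-[(2S)-3,3-dimethyloxiran-2-yl]-3-methylpent-1-en-3-ol | C=C[C@](C)(O)CC[C@@H]1OC1(C)C | intermediate
3 | (3S,6R)-6-ethenyl-2,2,6-trimethyl-3-(triisopropylsilyloxy)oxane (silyloxy cis to the C6 methyl) | C=C[C@@]1(C)CC[C@H](O[Si](C(C)C)(C(C)C)C(C)C)C(C)(C)O1 | intermediate
4 | 1-[(2R,5S)-2,6,6-trimethyl-5-(triisopropylsilyloxy)oxan-2-yl]ethan-1-one | CC(=O)[C@@]1(C)CC[C@H](O[Si](C(C)C)(C(C)C)C(C)C)C(C)(C)O1 | intermediate
5 | potassium enolate of 4 | [K+].C=C([O-])[C@@]1(C)CC[C@H](O[Si](C(C)C)(C(C)C)C(C)C)C(C)(C)O1 | intermediate (not isolated)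
6 | 1-[(2R,5S)-2,6,6-trimethyl-5-(triisopropylsilyloxy)oxan-2-yl]ethenyl trifluoromethanesulfonate | C=C(OS(=O)(=O)C(F)(F)F)[C@@]1(C)CC[C@H](O[Si](C(C)C)(C(C)C)C(C)C)C(C)(C)O1 | intermediate
7 | (4R)-limonene 1,2-oxide (cis/trans mixture at the epoxide) | CC(=C)[C@@H]1CCC2(C)OC2C1 | starting material
8 | (3R)-6-oxo-3-(prop-1-en-2-yl)heptanal | CC(=O)CC[C@H](CC=O)C(C)=C | intermediate
9 | (5S)-2-methyl-5-(prop-1-en-2-yl)cyclopent-1-ene-1-carbaldehyde | C=C(C)[C@@H]1CCC(C)=C1C=O | intermediate
10 | (5R)-5-(3-chloroprop-1-en-2-yl)-2-methylcyclopent-1-ene-1-carbaldehyde | C=C(CCl)[C@@H]1CCC(C)=C1C=O | intermediate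
11 | (5R)-2-methyl-5-[3-(trimethylsilyl)prop-1-en-2-yl]cyclopent-1-ene-1-carbaldehyde | C=C(C[Si](C)(C)C)[C@@H]1CCC(C)=C1C=O | intermediate
12 | dienol, 1-[(5R)-2-methyl-5-[3-(trimethylsilyl)prop-1-en-2-yl]cyclopent-1-en-1-yl]-2-[(2R,5S)-2,6,6-trimethyl-5-(triisopropylsilyloxy)oxan-2-yl]prop-2-en-1-ol (carbinol epimers) | C=C(C[Si](C)(C)C)[C@@H]1CCC(C)=C1C(O)C(=C)[C@@]2(C)CC[C@H](O[Si](C(C)C)(C(C)C)C(C)C)C(C)(C)O2 | intermediate
13 | dienone, the prop-2-en-1-one corresponding to 12 | C=C(C[Si](C)(C)C)[C@@H]1CCC(C)=C1C(=O)C(=C)[C@@]2(C)CC[C@H](O[Si](C(C)C)(C(C)C)C(C)C)C(C)(C)O2 | intermediate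
14 | potassium dienolate of 13 (C3=C4, C5=C6–OK) | [K+].C=C(C[Si](C)(C)C)[C@@H]1CC=C(C)C1=C([O-])C(=C)[C@@]2(C)CC[C@H](O[Si](C(C)C)(C(C)C)C(C)C)C(C)(C)O2 | intermediate (not isolated)
15 | cis ketone, 1-[(1R,5R)-2-methyl-5-[3-(trimethylsilyl)prop-1-en-2-yl]cyclopent-2-en-1-yl]-2-[(2R,5S)-2,6,6-trimethyl-5-(triisopropylsilyloxy)oxan-2-yl]prop-2-en-1-one | C=C(C[Si](C)(C)C)[C@@H]1CC=C(C)[C@@H]1C(=O)C(=C)[C@@]2(C)CC[C@H](O[Si](C(C)C)(C(C)C)C(C)C)C(C)(C)O2 | intermediate
16 | trichlorotitanium enolate (C6–OTiCl3, C6=C7) of 17 | C=C1CCC([C@@]2(C)CC[C@H](O[Si](C(C)C)(C(C)C)C(C)C)C(C)(C)O2)=C(O[Ti](Cl)(Cl)Cl)[C@H]2C(C)=CC[C@@H]12 | intermediate (not isolated)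
17 | hydroazulenone, (1R,5R,7S)-4-methyl-10-methylidene-7-[(2R,5S)-2,6,6-trimethyl-5-(triisopropylsilyloxy)oxan-2-yl]-cis-bicyclo[5.3.0]dec-3-en-6-one (dictyol numbering) | C=C1CC[C@@H]([C@@]2(C)CC[C@H](O[Si](C(C)C)(C(C)C)C(C)C)C(C)(C)O2)C(=O)[C@H]2C(C)=CC[C@@H]12 | intermediate
18 | hydroxy ketone, the 5-hydroxyoxane (C14–OH, 14S) corresponding to 17 | C=C1CC[C@@H]([C@@]2(C)CC[C@H](O)C(C)(C)O2)C(=O)[C@H]2C(C)=CC[C@@H]12 | intermediate
19 | C14 triflate of 18 | C=C1CC[C@@H]([C@@]2(C)CC[C@H](OS(=O)(=O)C(F)(F)F)C(C)(C)O2)C(=O)[C@H]2C(C)=CC[C@@H]12 | intermediate (not isolated)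
20 | 1-oxoniabicyclo[3.1.0]hexane triflate (O bonded to C11, C14 and C15) | C=C1CC[C@@H]([C@@]2(C)CC[C@H]3[O+]2C3(C)C)C(=O)[C@H]2C(C)=CC[C@@H]12.[O-]S(=O)(=O)C(F)(F)F | intermediate (not isolated)
21 | keto acetate, 6-oxo precursor of the target (11R,14R oxolane, C15 acetate) | C=C1CC[C@@H]([C@@]2(C)CC[C@H](C(C)(C)OC(C)=O)O2)C(=O)[C@H]2C(C)=CC[C@@H]12 | intermediate
22 | target | C=C1CC[C@@H]([C@@]2(C)CC[C@H](C(C)(C)OC(C)=O)O2)[C@@H](O)[C@H]2C(C)=CC[C@@H]12 | target

**Totals.** 15 steps in all. Longest linear sequence: 11 steps (steps 1–4 and 9–15 from 1; the branch from 7, steps 5–8 and 9–15, is equally long).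

**Steps most likely to fail**

Step 12. The allylsilane may add 1,2 to the carbonyl or be protodesilylated, the titanium enolate may expel the β-oxanyl oxygen, or the enolate may be protonated on the wrong face of C7. The fallback replaces the silane addition by a proton-transfer ene reaction that forms no enolate; it sets out from 9 (with 6) and comes back at 17. Enal 9 would be coupled directly with 6 under the conditions of step 9 to give the dienol F1, oxidised with Dess–Martin periodinane to the dienone F2, and deconjugated as in step 11 through the potassium dienolate F3 to the cis ketone F4. Me2AlCl (CH2Cl2, −78 to −20 °C) should then promote an intramolecular ene reaction of the isopropenyl group with the complexed enone: C8 bonds to the alkene terminus, a methyl hydrogen passes to C7 inside the transition state and the methyl becomes C20, giving 17.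

Step 11. The dienolate may be protonated on the face syn to the allyl group (trans ketone) or at the γ-carbon (return to 13), or the base may remove a C18 hydrogen. The fallback reverses the order of ring closure and deconjugation so that the bicyclic frame directs the protonation; it sets out from 13 and comes back at 17. TiCl4 (CH2Cl2, −78 °C) would cyclise 13 to the cross-conjugated titanium dienolate F5, protonated with MeOH to the bicyclic conjugated enone F6. Me3SiOTf/Et3N (CH2Cl2, 0 °C) should remove a C3 hydrogen (C7–H is shielded by the quaternary C11) to give the silyl dienol ether F7. MeLi (THF, −78 °C) would release the lithium dienolate F8, which AcOH should protonate at C5 from the convex face, anti to the C7 substituent, to give 17. In this order C7 is set before C5, by protonation of F5, which is less well controlled than in the main route.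

Step 14. Acetate may act as a base and the oxonium ion may lose a proton from a C15 methyl group (isopropenyl oxolane), or ion-pair return may give a labile tertiary triflate. The fallback separates ring contraction from acylation; it sets out from 18 and comes back at 21. After the same activation (Tf2O, hindered pyridine, −78 °C, through 19 and 20), the oxonium ion would be quenched with THF/aq NaHCO3, water being a poorer base, to give the tertiary alcohol F9. Acetylation of this hindered alcohol with Ac2O and catalytic Sc(OTf)3 (MeCN, −20 °C) should give 21.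

**Further compounds**

F1 | step 12 | dienol, 1-[(5S)-2-methyl-5-(prop-1-en-2-yl)cyclopent-1-en-1-yl]-2-[(2R,5S)-2,6,6-trimethyl-5-(triisopropylsilyloxy)oxan-2-yl]prop-2-en-1-ol (carbinol epimers) | C=C(C)[C@@H]1CCC(C)=C1C(O)C(=C)[C@@]2(C)CC[C@H](O[Si](C(C)C)(C(C)C)C(C)C)C(C)(C)O2
F2 | step 12 | dienone, the prop-2-en-1-one corresponding to F1 | C=C(C)[C@@H]1CCC(C)=C1C(=O)C(=C)[C@@]2(C)CC[C@H](O[Si](C(C)C)(C(C)C)C(C)C)C(C)(C)O2
F3 | step 12 | potassium dienolate of F2 | [K+].C=C(C)[C@@H]1CC=C(C)C1=C([O-])C(=C)[C@@]2(C)CC[C@H](O[Si](C(C)C)(C(C)C)C(C)C)C(C)(C)O2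
F4 | step 12 | cis ketone, 1-[(1R,5R)-2-methyl-5-(prop-1-en-2-yl)cyclopent-2-en-1-yl]-2-[(2R,5S)-2,6,6-trimethyl-5-(triisopropylsilyloxy)oxan-2-yl]prop-2-en-1-one | C=C(C)[C@@H]1CC=C(C)[C@@H]1C(=O)C(=C)[C@@]2(C)CC[C@H](O[Si](C(C)C)(C(C)C)C(C)C)C(C)(C)O2
F5 | step 11 | cross-conjugated trichlorotitanium dienolate (C4=C5, C6=C7, C6–OTiCl3) | C=C1CCC([C@@]2(C)CC[C@H](O[Si](C(C)C)(C(C)C)C(C)C)C(C)(C)O2)=C(O[Ti](Cl)(Cl)Cl)C2=C(C)CC[C@@H]12
F6 | step 11 | bicyclic conjugated enone (C4=C5, C6=O, C7 substituent β) | C=C1CC[C@@H]([C@@]2(C)CC[C@H](O[Si](C(C)C)(C(C)C)C(C)C)C(C)(C)O2)C(=O)C2=C(C)CC[C@@H]12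
F7 | step 11 | trimethylsilyl dienol ether (C3=C4, C5=C6–OSiMe3) | C=C1CC[C@@H]([C@@]2(C)CC[C@H](O[Si](C(C)C)(C(C)C)C(C)C)C(C)(C)O2)C(O[Si](C)(C)C)=C2C(C)=CC[C@@H]12
F8 | step 11 | lithium dienolate (C3=C4, C5=C6–OLi) | [Li+].C=C1CC[C@@H]([C@@]2(C)CC[C@H](O[Si](C(C)C)(C(C)C)C(C)C)C(C)(C)O2)C([O-])=C2C(C)=CC[C@@H]12
F9 | step 14 | tertiary alcohol, the C15 carbinol corresponding to 21 | C=C1CC[C@@H]([C@@]2(C)CC[C@H](C(C)(C)O)O2)C(=O)[C@H]2C(C)=CC[C@@H]12
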